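## The problem

Kanzonol X is an isoflavan: a chroman (aromatic ring A fused to the oxygen heterocycle, ring C) that carries a second resorcinol ring (ring B) at C3. C3 is the only stereocentre, so nothing in the molecule can relay its configuration. The R configuration must come from a reagent or an auxiliary, and because the centre is benzylic it should not stay next to a carbonyl group once it is set. Both aromatic rings are resorcinols with the prenyl group on the carbon between the two oxygens (C8 between O1 and the C7 hydroxyl, C3′ between the C2′ and C4′ hydroxyls). Direct electrophilic prenylation of a resorcinol does not reach that position. Both trisubstituted alkenes lie ortho to phenols. Strong acid adds the phenol across them (dimethylchroman formation), and hydrogenation, ozone and electrophilic oxidants destroy them, so benzyl ethers, late oxidations and forcing acid are excluded. The enabling feature is the substitution of ring A: C8a bears O1, C8 the prenyl group, C7 a hydroxyl, C6 and C5 hydrogen, and C4a the C4 methylene, while O1 is tied back to C4a through C2, C3 and C4. This is the pattern formed when an alkynyl ether (O1–C8a≡C8–prenyl) is annulated by a vinylketene (C6=C5–C4a=C7=O). The O1–C2–C3–C4 chain is just long enough to hold both partners in one molecule, so the annulation closes ring C as well as ring A.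

## Retrosynthesis

**37 to 36.** The last cut removes the two methoxymethyl groups from the ring B oxygens. These acetals direct both lithiations that build ring B and survive KH, alkyllithiums, hydrides and Grignard reagents. Silyl ethers would migrate under KH and benzyl ethers would need hydrogenolysis. The skeleton of 36 is no simpler than that of 37, but 36 is the form in which ring B can be carried. The forward reaction must cleave two aryl acetals without adding the freed phenols to the neighbouring alkenes.

**36 to 31.** Three bonds are cut: C8a–C4a, C7–C8 and C6–C7. Ring A dissolves into a vinylketene (C7, C4a, C5, C6) and an ynol ether (C8a, C8), and ring C opens at C8a–C4a. The neighbouring cuts (O1–C2 by Mitsunobu etherification, O1–C8a by aryl etherification, C4–C4a by Friedel–Crafts chemistry) all keep ring A intact. They therefore need a ring A building block with four contiguous substituents and two oxygens that must be told apart. The chosen cut replaces that block by an open chain on ring B with one stereocentre, diazo ketone 31. The forward reaction must proceed through vinylketene 32, cyclobutenone 33, dienylketene 34 and dienone 35. It must join C8 to C7 and not to C4a, and it must leave C3 untouched.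

**31 to 28 to 27.** The diazo group is traced back to the only enolisable α-carbon of vinyl ketone 28, and the ketone to allylic alcohol 27. The carbonyl group is unveiled this late because the ynol ether is made with n-BuLi, which no ketone survives. The forward steps need an oxidant that spares the ynol ether and a diazo transfer that tolerates an unsubstituted enone.

**27 to 25 and 3.** The C8–CH2 bond to the prenyl group is cut and the alkyne is returned to a 1,2-dichlorovinyl ether. Direct O-alkynylation of an alcohol with a preformed prenylated haloalkyne is not a dependable reaction, whereas the dichlorovinyl ether to lithium alkynyl ether sequence is standard. The forward reaction must alkylate the acetylide carbon with prenyl bromide 3 at its primary carbon, in the presence of a lithium alkoxide.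

**25 to 17.** The C7–C5 bond is cut to aldehyde 23 and vinylmagnesium bromide 24. Aldehyde 23 goes back through alcohol 22 to the terminal alkene of 20, and the O1–C8a bond is cut to alcohol 17 and trichloroethylene 18. The dichlorovinyl ether is put on first so that it also protects O1 during the chain extension. A separate silyl protection and removal would cost two steps. The hydroboration must select the monosubstituted alkene over two prenyl groups and the chlorinated enol ether.

**17 to 13 and 14.** The C3–C4 bond is cut: alcohol 17 comes from imide 16, and 16 from arylacetyl imide 13 and allyl bromide 14. The allyl group gives a three-carbon arm whose end is easily told apart from the O1 arm. The alternative cut at C3–C1′ (asymmetric conjugate arylation of a butenolide) is about as short but less predictable for an ortho-substituted aryl nucleophile. The precursor 13 has no stereocentre at C3. The forward alkylation must be face-selective and must not epimerise the α-aryl centre.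

**13 to 1.** Imide 13 comes from acid 10 and auxiliary 11. Acid 10 comes from alcohol 8, made from arene 5 and ethylene oxide 6 through aryllithium 7 (cut at C1′–CH2). Arene 5 comes from 2 and prenyl bromide 3 (cut at C3′–prenyl), and 2 from resorcinol 1. Both ring B carbon–carbon bonds are made by acetal-directed ortho-lithiation. Compounds 2 and 5 are symmetric, so neither lithiation has a regiochemical choice.

## Roads not taken

**Alternative 1:** conjunctive coupling on a vinylboron linchpin. The cuts are C3–C1′ and C4–C4a. Aryllithium 7 would add to a vinylboronic ester, and the ate complex would couple with ring A bromide A1 under Pd(OAc)2 and the ferrocenyl diphosphine MandyPhos. The 1,2-shift of the ring B aryl group from boron to carbon forms C3–C1′ and sets C3, and reductive elimination forms C4–C4a, giving boronic ester A2. No ring closes. The finish would need one-carbon Matteson homologation, oxidation, desilylation, Mitsunobu closure of ring C and deprotection.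

- Merits: it is the most convergent plan, the asymmetric step is catalytic, the reaction class is established, and the route would probably be shorter than the chosen one.
- Weak points: the migrating aryl group has an ortho acetal buttressed by the prenyl group, and A1 is ortho-substituted as well. A1 also needs two different oxygen protecting groups on a symmetric 2-prenylresorcinol and a bromine on the fourth contiguous carbon. The hindered benzylic boronic ester must then be homologated.
- Comparison: Alternative 1 is better in step count and in precedent for its key step. The chosen plan sets against this a substrate-insensitive auxiliary alkylation for C3, no differentiated tetrasubstituted ring A piece, and closure of both rings in one operation.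

**Alternative 2:** ring B grown by intermolecular benzannulation. The cuts are C2′–C3′, C4′–C5′ and C1′–C2′. Photochemical Wolff rearrangement of chromanyl diazo enone A3 would give a vinylketene that combines with siloxyalkyne A4 by [2+2] addition, 4π opening and 6π closure to give bis(silyl ether) A5. Fluoride then gives the target.

- Merits: this is the known intermolecular reaction with a siloxyalkyne, and the last step uses fluoride instead of acid, which is kinder to the prenylphenols than the chosen end game.
- Weak points: only one ring is built. Rings A and C, with the difficult C8 prenyl pattern and C3 in place, must be made first by other means. In A3 the C3 hydrogen is allylic and γ to the ketone, so the base needed for diazo transfer can erode the configuration. The intermolecular cycloaddition needs excess alkyne.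
- Comparison: Alternative 2 is safer in its key step and its deprotection. The chosen plan offers a key step that makes two rings and puts C3 two saturated carbons away from any acidifying group.

**Alternative 3:** carbene C–H insertion through a temporary dihydrobenzofuran. The cut is C3–C4. The divalent-rhodium dimer Rh2(S-PTTL)4 would decompose aryldiazoacetate A6, and the carbene carbon (C3) would insert into the benzylic ether C–H bond (C4) to give cis-dihydrobenzofuran A7.

- Merits: catalytic asymmetric C–H insertions of this kind are well known, and A6 is assembled convergently by O-benzylation.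
- Weak points: the benzylic C4–O bond must later be cleaved reductively beside two prenyl alkenes, with hydrogenolysis excluded. The C4 stereocentre is made only to be destroyed. After cleavage two ortho phenols compete for ring closure onto C2 (five- against six-membered), which forces a reprotection. The ester-bearing C3 can epimerise, and once C4 is flattened this becomes loss of enantiopurity. Five or six steps follow the key step.
- Comparison: Alternative 3 has the better precedent for its key step. The chosen plan has a one-step end game and no reductive step.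

Key step: step 15

## Route

Remark: the carbinol centre made in step 11 and the transient centres of 30 and 33 are not controlled. They are erased in steps 13, 14 and 15, so these compounds are carried as epimer mixtures at those positions only.

Abbreviations: Ar = 2,4-bis(methoxymethoxy)-3-(3-methylbut-2-en-1-yl)phenyl (protected ring B); prenyl = 3-methylbut-2-en-1-yl. Atom labels follow isoflavan numbering.

Step 1
Reactants: 1 resorcinol
Product: 2 1,3-bis(methoxymethoxy)benzene
Conditions: NaH, MOMCl, DMF, 0 °C → rt
Reagents that add atoms: chloromethyl methyl ether COCCl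
Why: Williamson-type alkylation of both phenoxides; the acetals direct the two lithiations that follow and survive every basic and organometallic step.

Step 2
Reactants: 2 1,3-bis(methoxymethoxy)benzene; 3 prenyl bromide (1-bromo-3-methylbut-2-ene)
Product: 5 1,3-bis(methoxymethoxy)-2-(3-methylbut-2-en-1-yl)benzene, via 2-lithio-1,3-bis(methoxymethoxy)benzene 4 (not isolated)
Conditions: n-BuLi, THF, 0 °C → rt; then CuI (10 mol %), prenyl bromide, −78 °C → rt
Reagents that add atoms: none
Why: Directed ortho-metalation takes place at the carbon flanked by both acetal oxygens, and copper-assisted SN2 alkylation of the aryllithium puts the prenyl group between the two oxygens.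

Step 3
Reactants: 5 1,3-bis(methoxymethoxy)-2-(3-methylbut-2-en-1-yl)benzene; 6 ethylene oxide
Product: 8 2-Ar-ethan-1-ol, via aryllithium Ar-Li 7 (not isolated)
Conditions: n-BuLi, TMEDA, THF, −20 → 0 °C; then ethylene oxide, −20 °C → rt
Reagents that add atoms: none
Why: Second directed ortho-metalation; 5 is symmetric, so only one kind of ring position next to an acetal exists, and ring opening of the epoxide by the aryllithium gives the 2-arylethanol.

Step 4
Reactants: 8 2-Ar-ethan-1-ol
Product: 10 Ar-acetic acid, via Ar-acetaldehyde 9 (not isolated)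
Conditions: TEMPO (cat.), PhI(OAc)2, MeCN/H2O, rt
Reagents that add atoms: water O
Why: Nitroxyl-catalysed oxidation takes the primary alcohol through the aldehyde hydrate to the acid without chlorine-based oxidants, so the prenyl alkene, the electron-rich ring and the acetals should be left alone.

Step 5
Reactants: 10 Ar-acetic acid; 11 (4R)-4-benzyl-1,3-oxazolidin-2-one
Product: 13 (4R)-4-benzyl-3-(Ar-acetyl)-1,3-oxazolidin-2-one, via mixed pivalic anhydride 12 (not isolated)
Conditions: PivCl, Et3N, THF, −20 °C; then LiCl, 11, −20 °C → rt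
Reagents that add atoms: none
Why: N-acylation of the auxiliary through the mixed anhydride, with LiCl activating the oxazolidinone; no strong base is present.

Step 6
Reactants: 13 (4R)-4-benzyl-3-(Ar-acetyl)-1,3-oxazolidin-2-one; 14 allyl bromide
Product: 16 (4R)-4-benzyl-3-[(2R)-2-Ar-pent-4-enoyl]-1,3-oxazolidin-2-one, via sodium Z-enolate 15 (not isolated)
Conditions: NaN(SiMe3)2, THF, −78 °C; then allyl bromide, −78 → −45 °C; AcOH quench
Reagents that add atoms: none
Why: Evans alkylation: the chelated Z-enolate is shielded on one face by the benzyl group of the auxiliary, so allyl bromide enters from the other face and sets C3 (2R in the acyl chain with the R auxiliary, because aryl outranks the incoming allyl group); the cold acidic quench guards against epimerisation of the α-aryl imide.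

Step 7
Reactants: 16 (4R)-4-benzyl-3-[(2R)-2-Ar-pent-4-enoyl]-1,3-oxazolidin-2-one
Product: 17 (2R)-2-Ar-pent-4-en-1-ol
Conditions: LiBH4, MeOH (1 equiv), Et2O, 0 °C
Reagents that add atoms: none
Why: Reductive cleavage of the imide at the exocyclic carbonyl releases the primary alcohol and the reusable auxiliary; from here on C3 is no longer next to a carbonyl group.

Step 8
Reactants: 17 (2R)-2-Ar-pent-4-en-1-ol; 18 trichloroethylene
Product: 20 (E)-1,2-dichloroethenyl (2R)-2-Ar-pent-4-en-1-yl ether, via potassium alkoxide 19 (not isolated)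
Conditions: KH, THF, 0 °C → rt; then Cl2C=CHCl, −50 °C → rt
Reagents that add atoms: none
Why: The alkoxide adds anti to dichloroacetylene formed in the flask from trichloroethylene, the standard entry to alkynyl ethers; the dichlorovinyl ether also protects O1 during the chain extension.

Step 9
Reactants: 20 (E)-1,2-dichloroethenyl (2R)-2-Ar-pent-4-en-1-yl ether
Product: 22 (4R)-4-Ar-5-{[(E)-1,2-dichloroethenyl]oxy}pentan-1-ol, via B-alkyl-9-BBN adduct 21 (not isolated)
Conditions: 9-BBN, THF, 0 °C → rt; then NaOH, H2O2, 0 °C
Reagents that add atoms: hydrogen peroxide OO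
Why: Anti-Markovnikov hydroboration–oxidation; 9-BBN selects the monosubstituted alkene over the trisubstituted prenyl alkene and the electron-poor dichlorovinyl ether.

Step 10
Reactants: 22 (4R)-4-Ar-5-{[(E)-1,2-dichloroethenyl]oxy}pentan-1-ol
Product: 23 (4R)-4-Ar-5-{[(E)-1,2-dichloroethenyl]oxy}pentanal
Conditions: DMP, CH2Cl2, 0 °C → rt
Reagents that add atoms: none
Why: Dess–Martin oxidation stops at the aldehyde and leaves alkenes, acetals and the vinyl chlorides alone; the stereocentre is γ to the new carbonyl and cannot epimerise.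

Step 11
Reactants: 23 (4R)-4-Ar-5-{[(E)-1,2-dichloroethenyl]oxy}pentanal; 24 vinylmagnesium bromide
Product: 25 (6R)-6-Ar-7-{[(E)-1,2-dichloroethenyl]oxy}hept-1-en-3-ol (both C3 epimers)
Conditions: CH2=CHMgBr, THF, −78 °C
Reagents that add atoms: none
Why: Grignard 1,2-addition brings in C5 and C6; the carbinol centre is formed without control and is oxidised away in step 13.

Step 12
Reactants: 25 (6R)-6-Ar-7-{[(E)-1,2-dichloroethenyl]oxy}hept-1-en-3-ol; 3 prenyl bromide
Product: 27 (6R)-6-Ar-7-[(5-methylhex-4-en-1-yn-1-yl)oxy]hept-1-en-3-ol (both C3 epimers), via dilithio alkoxide acetylide 26 (not isolated)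
Conditions: n-BuLi (3.2 equiv), THF, −78 → −40 °C; then DMPU, prenyl bromide (1.05 equiv), −78 → −20 °C
Reagents that add atoms: none
Why: One equivalent of base deprotonates the hydroxyl and two convert the dichlorovinyl ether into the lithium alkynyl ether by elimination and chlorine–lithium exchange; the acetylide carbon is then alkylated at the primary carbon of the allylic bromide, and the alkoxide is expected to stay unalkylated, as in the C-alkylation of alkynol dianions.

Step 13
Reactants: 27 (6R)-6-Ar-7-[(5-methylhex-4-en-1-yn-1-yl)oxy]hept-1-en-3-ol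
Product: 28 (6R)-6-Ar-7-[(5-methylhex-4-en-1-yn-1-yl)oxy]hept-1-en-3-one
Conditions: MnO2 (activated, excess), CH2Cl2, rt
Reagents that add atoms: none
Why: Allylic alcohol oxidation on the neutral surface of manganese dioxide should spare the acid-sensitive ynol ether, the skipped enyne and the acetals.

Step 14
Reactants: 28 (6R)-6-Ar-7-[(5-methylhex-4-en-1-yn-1-yl)oxy]hept-1-en-3-one
Product: 31 (6R)-6-Ar-4-diazo-7-[(5-methylhex-4-en-1-yn-1-yl)oxy]hept-1-en-3-one, via lithium dienolate 29 (not isolated), via trifluoroacetyl diketone 30 (not isolated)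
Conditions: LiN(SiMe3)2, THF, −78 °C; CF3CO2CH2CF3, −78 °C; then MsN3 (1.2 equiv), Et3N, H2O, MeCN, 0 °C → rt
Reagents that add atoms: methanesulfonyl azide CS(=O)(=O)N=[N+]=[N-]
Why: Detrifluoroacetylative (Regitz-type) diazo transfer, the established route to α′-diazo enones: the vinyl side has no α-hydrogen, so enolisation and trifluoroacetylation can only occur at C4 of the heptenone, and the activated diketone passes the diazo group on with loss of the trifluoroacetyl group; the stereocentre has no acidic hydrogen.

Step 15
Reactants: 31 (6R)-6-Ar-4-diazo-7-[(5-methylhex-4-en-1-yn-1-yl)oxy]hept-1-en-3-one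
Product: 36 (3R)-3-Ar-8-(3-methylbut-2-en-1-yl)-3,4-dihydro-2H-chromen-7-ol, via vinylketene 32 (not isolated), via cyclobutenone 33 (not isolated), via dienylketene 34 (not isolated), via cyclohexadienone 35 (not isolated)
Conditions: hν (300 nm, Pyrex), degassed ClCH2CH2Cl (0.005 M), 20 °C; then 80 °C in the dark
Reagents that add atoms: none
Why: Proposed new method: light expels nitrogen from the α-diazo ketone and the vinyl group migrates to the diazo carbon (Wolff rearrangement), giving vinylketene 32 whose carbonyl carbon is C7 and whose α-carbon is C4a; the nucleophilic alkyne carbon C8 of the tethered ynol ether adds to C7 while C8a bonds to C4a ([2+2] cycloaddition) to give cyclobutenone 33, which opens by 4π electrocyclic cleavage of C4a–C7 to dienylketene 34, closes by 6π electrocyclisation of C6 onto C7 to dienone 35 and tautomerises to phenol 36; the closest known reaction type is the intermolecular Danheiser benzannulation of vinylketenes (from α-diazo ketones or cyclobutenones) with alkoxy- and siloxyalkynes. Ring C closes in the cycloaddition as the six-membered ring of a 2-oxabicyclo[4.2.0]octenone, through the four-atom tether O1–C2–C3–C4; ring A closes by the thermally allowed disrotatory 6π electrocyclisation of 34, in which the C8a=C4a double bond held inside ring C keeps the ketene and the vinyl group cis. No stereocentre is created: the quaternary C4a of 33 is transient and both epimers open to the same 34, while C3 is separated from the ketene by the C4 methylene, has no acidic hydrogen and should keep its R configuration. The step needs the [2+2] regiochemistry C8-to-C7, which the polarisation of the ynol ether and the tether both enforce (the reverse orientation would need a bridged ring). It also needs the ketene to choose the ynol ether over the two prenyl alkenes and over dimerisation, which the far higher nucleophilicity of the alkynyl ether, the six-ring geometry and high dilution should secure. Irradiation through Pyrex spares the aryl ethers, and heating only after the ynol ether has been consumed avoids its thermal retro-ene fragmentation.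

Step 16
Reactants: 36 (3R)-3-Ar-8-(3-methylbut-2-en-1-yl)-3,4-dihydro-2H-chromen-7-ol
Product: 37 kanzonol X
Conditions: HCl (conc. aq, few equiv), MeOH, 0 °C → rt
Reagents that add atoms: none
Why: Acid-catalysed acetal exchange with methanol removes both methoxymethyl ethers as dimethoxymethane; dilute HCl in methanol at room temperature is the kind of condition under which ortho-prenylphenols are known to survive, and C3 is not affected.

## Compound list

1 | resorcinol (benzene-1,3-diol) | Oc1cccc(O)c1 | starting material
2 | 1,3-bis(methoxymethoxy)benzene | COCOc1cccc(OCOC)c1 | intermediate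
3 | prenyl bromide (1-bromo-3-methylbut-2-ene) | CC(C)=CCBr | starting material
4 | 2-lithio-1,3-bis(methoxymethoxy)benzene | [Li]c1c(OCOC)cccc1OCOC | intermediate
5 | 1,3-bis(methoxymethoxy)-2-(3-methylbut-2-en-1-yl)benzene | CC(C)=CCc1c(OCOC)cccc1OCOC | intermediate
6 | ethylene oxide (oxirane) | C1CO1 | starting material
7 | [2,4-bis(methoxymethoxy)-3-(3-methylbut-2-en-1-yl)phenyl]lithium (Ar-Li) | CC(C)=CCc1c(OCOC)ccc([Li])c1OCOC | intermediate
8 | 2-[2,4-bis(methoxymethoxy)-3-(3-methylbut-2-en-1-yl)phenyl]ethan-1-ol (2-Ar-ethan-1-ol) | CC(C)=CCc1c(OCOC)ccc(CCO)c1OCOC | intermediate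
9 | Ar-acetaldehyde | CC(C)=CCc1c(OCOC)ccc(CC=O)c1OCOC | intermediate
10 | Ar-acetic acid | CC(C)=CCc1c(OCOC)ccc(CC(=O)O)c1OCOC | intermediate
11 | (4R)-4-benzyl-1,3-oxazolidin-2-one | O=C1N[C@H](Cc2ccccc2)CO1 | starting material
12 | Ar-acetic pivalic anhydride | CC(C)=CCc1c(OCOC)ccc(CC(=O)OC(=O)C(C)(C)C)c1OCOC | intermediate
13 | (4R)-4-benzyl-3-(Ar-acetyl)-1,3-oxazolidin-2-one | CC(C)=CCc1c(OCOC)ccc(CC(=O)N2[C@H](Cc3ccccc3)COC2=O)c1OCOC | intermediate
14 | allyl bromide (3-bromoprop-1-ene) | C=CCBr | starting material
15 | sodium (Z)-enolate of 13 | CC(C)=CCc1c(OCOC)ccc(/C=C(\O[Na])N2[C@H](Cc3ccccc3)COC2=O)c1OCOC | intermediate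
16 | (4R)-4-benzyl-3-[(2R)-2-Ar-pent-4-enoyl]-1,3-oxazolidin-2-one | CC(C)=CCc1c(OCOC)ccc([C@@H](CC=C)C(=O)N2[C@H](Cc3ccccc3)COC2=O)c1OCOC | intermediate
17 | (2R)-2-Ar-pent-4-en-1-ol | CC(C)=CCc1c(OCOC)ccc([C@@H](CC=C)CO)c1OCOC | intermediate
18 | trichloroethylene | ClC=C(Cl)Cl | starting material
19 | potassium (2R)-2-Ar-pent-4-en-1-olate | CC(C)=CCc1c(OCOC)ccc([C@@H](CC=C)CO[K])c1OCOC | intermediate
20 | (E)-1,2-dichloroethenyl (2R)-2-Ar-pent-4-en-1-yl ether | CC(C)=CCc1c(OCOC)ccc([C@@H](CC=C)CO/C(Cl)=C\Cl)c1OCOC | intermediate
21 | 9-[(4R)-4-Ar-5-{[(E)-1,2-dichloroethenyl]oxy}pentyl]-9-borabicyclo[3.3.1]nonane | CC(C)=CCc1c(OCOC)ccc([C@@H](CCCB2C3CCCC2CCC3)CO/C(Cl)=C\Cl)c1OCOC | intermediate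
22 | (4R)-4-Ar-5-{[(E)-1,2-dichloroethenyl]oxy}pentan-1-ol | CC(C)=CCc1c(OCOC)ccc([C@@H](CCCO)CO/C(Cl)=C\Cl)c1OCOC | intermediate
23 | (4R)-4-Ar-5-{[(E)-1,2-dichloroethenyl]oxy}pentanal | CC(C)=CCc1c(OCOC)ccc([C@@H](CCC=O)CO/C(Cl)=C\Cl)c1OCOC | intermediate
24 | vinylmagnesium bromide | C=C[Mg]Br | starting material
25 | (6R)-6-Ar-7-{[(E)-1,2-dichloroethenyl]oxy}hept-1-en-3-ol (both C3 epimers) | CC(C)=CCc1c(OCOC)ccc([C@@H](CCC(O)C=C)CO/C(Cl)=C\Cl)c1OCOC | intermediate
26 | lithium (6R)-6-Ar-7-[(lithioethynyl)oxy]hept-1-en-3-olate | CC(C)=CCc1c(OCOC)ccc([C@@H](CCC(O[Li])C=C)COC#C[Li])c1OCOC | intermediate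
27 | (6R)-6-Ar-7-[(5-methylhex-4-en-1-yn-1-yl)oxy]hept-1-en-3-ol (both C3 epimers) | CC(C)=CCc1c(OCOC)ccc([C@@H](CCC(O)C=C)COC#CCC=C(C)C)c1OCOC | intermediate
28 | (6R)-6-Ar-7-[(5-methylhex-4-en-1-yn-1-yl)oxy]hept-1-en-3-one | CC(C)=CCc1c(OCOC)ccc([C@@H](CCC(=O)C=C)COC#CCC=C(C)C)c1OCOC | intermediate
29 | lithium dienolate of 28 | CC(C)=CCc1c(OCOC)ccc([C@@H](CC=C(O[Li])C=C)COC#CCC=C(C)C)c1OCOC | intermediate
30 | (6R)-6-Ar-7-[(5-methylhex-4-en-1-yn-1-yl)oxy]-4-(trifluoroacetyl)hept-1-en-3-one (both C4 epimers) | CC(C)=CCc1c(OCOC)ccc([C@@H](CC(C(=O)C(F)(F)F)C(=O)C=C)COC#CCC=C(C)C)c1OCOC | intermediate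
31 | (6R)-6-Ar-4-diazo-7-[(5-methylhex-4-en-1-yn-1-yl)oxy]hept-1-en-3-one | CC(C)=CCc1c(OCOC)ccc([C@@H](CC(=[N+]=[N-])C(=O)C=C)COC#CCC=C(C)C)c1OCOC | intermediate
32 | (4R)-4-Ar-2-ethenyl-5-[(5-methylhex-4-en-1-yn-1-yl)oxy]pent-1-en-1-one (vinylketene) | CC(C)=CCc1c(OCOC)ccc([C@@H](CC(C=C)=C=O)COC#CCC=C(C)C)c1OCOC | intermediate
33 | (4R)-4-Ar-6-ethenyl-8-(3-methylbut-2-en-1-yl)-2-oxabicyclo[4.2.0]oct-1(8)-en-7-one (both C6 epimers) | CC(C)=CCc1c(OCOC)ccc([C@@H]2COC3=C(CC=C(C)C)C(=O)C3(C=C)C2)c1OCOC | intermediate
34 | 2-[(3R)-3-Ar-5-ethenyl-3,4-dihydro-2H-pyran-6-yl]-5-methylhexa-1,4-dien-1-one (dienylketene) | CC(C)=CCc1c(OCOC)ccc([C@@H]2COC(C(CC=C(C)C)=C=O)=C(C=C)C2)c1OCOC | intermediate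
35 | (3R)-3-Ar-8-(3-methylbut-2-en-1-yl)-2,3,4,6-tetrahydro-7H-chromen-7-one | CC(C)=CCc1c(OCOC)ccc([C@@H]2COC3=C(CC=C(C)C)C(=O)CC=C3C2)c1OCOC | intermediate
36 | (3R)-3-Ar-8-(3-methylbut-2-en-1-yl)-3,4-dihydro-2H-chromen-7-ol (kanzonol X 2′,4′-bis(methoxymethyl) ether) | CC(C)=CCc1c(OCOC)ccc([C@@H]2COc3c(ccc(O)c3CC=C(C)C)C2)c1OCOC | intermediate
37 | kanzonol X, (3R)-3-[2,4-dihydroxy-3-(3-methylbut-2-en-1-yl)phenyl]-8-(3-methylbut-2-en-1-yl)-3,4-dihydro-2H-chromen-7-ol | CC(C)=CCc1c(O)ccc([C@@H]2COc3c(ccc(O)c3CC=C(C)C)C2)c1O | target

## Step count and risk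

Total step count: 16. Longest linear sequence: 16 steps (1 to 37).

**Step 15 (key step).**
- Risk: the carbene or the ketene may be diverted. Possible processes are a 1,2-hydrogen shift from C4 competing with vinyl migration, ketene dimerisation or addition to a prenyl alkene if the tethered cycloaddition is slow, arrest at the cyclobutenone stage, and photodegradation of the phenolic product.
- Fallback (known chemistry: Evans alkylation and Mitsunobu etherification): it sets out from arene 5 and imide 13 and returns at 36. Aryllithium 7, made from 5 as in step 3, is formylated with DMF to 2,4-bis(methoxymethoxy)-3-prenylbenzaldehyde F1. HCl in MeOH gives 2,4-dihydroxy-3-prenylbenzaldehyde F2. Allyl bromide 14 and K2CO3 give the bis(allyl ether) aldehyde F3, NaBH4 gives benzylic alcohol F4, and CBr4/PPh3 gives benzylic bromide F5. Enolate 15 of imide 13 is alkylated with F5, under the same facial control as in step 6, to give benzylated imide F6. LiBH4 gives primary alcohol F7. Pd(PPh3)4 and morpholine remove both allyl ethers to give triol F8. Intramolecular Mitsunobu etherification (PPh3, DIAD) of the primary alcohol with the ortho phenol closes ring C and gives 36.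

**Step 14.**
- Risk: the vinyl ketone may be lost during enolisation by conjugate addition of the amide base or of the enolate to a second enone (oligomerisation). The diazo group may add as a dipole to the unsubstituted enone on concentration. The sulfonyl azide may add to the ynol ether.
- Fallback (the vinyl terminus is blocked by a removable silyl group): it sets out from aldehyde 23 and returns at 37. (E)-2-(Trimethylsilyl)ethenyllithium F9, from commercial (E)-(2-bromoethenyl)trimethylsilane and t-BuLi, adds to 23 to give silylated allylic alcohol F10. The operations of steps 12 and 13 give ynol ether alcohol F11 and β-silyl enone F12, a poor Michael acceptor and dipolarophile. Diazo transfer as in step 14 gives diazo ketone F13. Irradiation as in step 15 gives 6-trimethylsilyl isoflavan F14. The silyl group is ortho to the phenol and para to O1, so it should be lost by ipso-protonation under the acid of step 16 together with the acetals, giving 37.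

**Step 12.**
- Risk: O-prenylation of the lithium alkoxide, SN2′ attack giving the tertiary isomer, or base-induced isomerisation of the skipped enyne.
- Fallback (masked hydroxyl and copper-mediated coupling): it sets out from 25 and returns at 27. TBSCl and imidazole give silyl ether F15. n-BuLi (2.2 equiv), then CuBr·SMe2 and prenyl bromide 3 in THF, give the silylated ynol ether F16 through the alkynylcopper species. TBAF gives 27.

**Step 16.**
- Risk: acid-catalysed addition of a freed phenol to the neighbouring prenyl alkene (dimethylchroman formation) before both acetals are gone.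
- Fallback (non-protic, two stages): it sets out from 36 and returns at 37. Et3SiOTf and 2,2′-bipyridyl in CH2Cl2 exchange both aryl methoxymethyl ethers for triethylsilyl ethers and silylate the C7 phenol, giving tris(triethylsilyl) ether F17. TBAF buffered with AcOH gives 37.

## Further compounds

F1 | step 15 | 2,4-bis(methoxymethoxy)-3-(3-methylbut-2-en-1-yl)benzaldehyde | CC(C)=CCc1c(OCOC)ccc(C=O)c1OCOC
F2 | step 15 | 2,4-dihydroxy-3-(3-methylbut-2-en-1-yl)benzaldehyde | CC(C)=CCc1c(O)ccc(C=O)c1O
F3 | step 15 | 3-(3-methylbut-2-en-1-yl)-2,4-bis(prop-2-en-1-yloxy)benzaldehyde | CC(C)=CCc1c(OCC=C)ccc(C=O)c1OCC=C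
F4 | step 15 | [3-(3-methylbut-2-en-1-yl)-2,4-bis(prop-2-en-1-yloxy)phenyl]methanol | CC(C)=CCc1c(OCC=C)ccc(CO)c1OCC=C
F5 | step 15 | 1-(bromomethyl)-3-(3-methylbut-2-en-1-yl)-2,4-bis(prop-2-en-1-yloxy)benzene | CC(C)=CCc1c(OCC=C)ccc(CBr)c1OCC=C
F6 | step 15 | (4R)-4-benzyl-3-{(2R)-2-Ar-3-[3-(3-methylbut-2-en-1-yl)-2,4-bis(prop-2-en-1-yloxy)phenyl]propanoyl}-1,3-oxazolidin-2-one | CC(C)=CCc1c(OCOC)ccc([C@@H](Cc2ccc(OCC=C)c(CC=C(C)C)c2OCC=C)C(=O)N2[C@H](Cc3ccccc3)COC2=O)c1OCOC
F7 | step 15 | (2R)-2-Ar-3-[3-(3-methylbut-2-en-1-yl)-2,4-bis(prop-2-en-1-yloxy)phenyl]propan-1-ol | CC(C)=CCc1c(OCOC)ccc([C@@H](Cc2ccc(OCC=C)c(CC=C(C)C)c2OCC=C)CO)c1OCOC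
F8 | step 15 | 4-[(2R)-2-Ar-3-hydroxypropyl]-2-(3-methylbut-2-en-1-yl)benzene-1,3-diol | CC(C)=CCc1c(OCOC)ccc([C@@H](Cc2ccc(O)c(CC=C(C)C)c2O)CO)c1OCOC
F9 | step 14 | (E)-2-(trimethylsilyl)ethenyllithium | [Li]/C=C/[Si](C)(C)C
F10 | step 14 | (1E,6R)-6-Ar-7-{[(E)-1,2-dichloroethenyl]oxy}-1-(trimethylsilyl)hept-1-en-3-ol (both C3 epimers) | CC(C)=CCc1c(OCOC)ccc([C@@H](CCC(O)/C=C/[Si](C)(C)C)CO/C(Cl)=C\Cl)c1OCOC
F11 | step 14 | (1E,6R)-6-Ar-7-[(5-methylhex-4-en-1-yn-1-yl)oxy]-1-(trimethylsilyl)hept-1-en-3-ol (both C3 epimers) | CC(C)=CCc1c(OCOC)ccc([C@@H](CCC(O)/C=C/[Si](C)(C)C)COC#CCC=C(C)C)c1OCOC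
F12 | step 14 | (1E,6R)-6-Ar-7-[(5-methylhex-4-en-1-yn-1-yl)oxy]-1-(trimethylsilyl)hept-1-en-3-one | CC(C)=CCc1c(OCOC)ccc([C@@H](CCC(=O)/C=C/[Si](C)(C)C)COC#CCC=C(C)C)c1OCOC
F13 | step 14 | (1E,6R)-6-Ar-4-diazo-7-[(5-methylhex-4-en-1-yn-1-yl)oxy]-1-(trimethylsilyl)hept-1-en-3-one | CC(C)=CCc1c(OCOC)ccc([C@@H](CC(=[N+]=[N-])C(=O)/C=C/[Si](C)(C)C)COC#CCC=C(C)C)c1OCOC
F14 | step 14 | (3R)-3-Ar-8-(3-methylbut-2-en-1-yl)-6-(trimethylsilyl)-3,4-dihydro-2H-chromen-7-ol | CC(C)=CCc1c(OCOC)ccc([C@@H]2COc3c(cc([Si](C)(C)C)c(O)c3CC=C(C)C)C2)c1OCOC
F15 | step 12 | tert-butyldimethylsilyl ether of 25 (both C3 epimers) | CC(C)=CCc1c(OCOC)ccc([C@@H](CCC(O[Si](C)(C)C(C)(C)C)C=C)CO/C(Cl)=C\Cl)c1OCOC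
F16 | step 12 | tert-butyldimethylsilyl ether of 27 (both C3 epimers) | CC(C)=CCc1c(OCOC)ccc([C@@H](CCC(O[Si](C)(C)C(C)(C)C)C=C)COC#CCC=C(C)C)c1OCOC
F17 | step 16 | kanzonol X 7,2′,4′-tris(triethylsilyl) ether | CC(C)=CCc1c(O[Si](CC)(CC)CC)ccc([C@@H]2COc3c(ccc(O[Si](CC)(CC)CC)c3CC=C(C)C)C2)c1O[Si](CC)(CC)CC
A1 | alternative 1 | 1-bromo-2-(tert-butyldimethylsilyloxy)-4-(methoxymethoxy)-3-(3-methylbut-2-en-1-yl)benzene | Brc1ccc(OCOC)c(CC=C(C)C)c1O[Si](C)(C)C(C)(C)C
A2 | alternative 1 | 2-{(1R)-1-Ar-2-[2-(tert-butyldimethylsilyloxy)-4-(methoxymethoxy)-3-(3-methylbut-2-en-1-yl)phenyl]ethyl}-4,4,5,5-tetramethyl-1,3,2-dioxaborolane | CC(C)=CCc1c(OCOC)ccc([C@@H](Cc2ccc(OCOC)c(CC=C(C)C)c2O[Si](C)(C)C(C)(C)C)B2OC(C)(C)C(C)(C)O2)c1OCOC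
A3 | alternative 2 | (3E)-1-diazo-4-[(3R)-8-(3-methylbut-2-en-1-yl)-7-(triisopropylsilyloxy)-3,4-dihydro-2H-chromen-3-yl]but-3-en-2-one | [N-]=[N+]=CC(=O)/C=C/[C@@H]1COc2c(ccc(O[Si](C(C)C)(C(C)C)C(C)C)c2CC=C(C)C)C1
A4 | alternative 2 | triisopropyl[(5-methylhex-4-en-1-yn-1-yl)oxy]silane | CC(C)=CCC#CO[Si](C(C)C)(C(C)C)C(C)C
A5 | alternative 2 | (3R)-kanzonol X 7,4′-bis(triisopropylsilyl) ether | CC(C)=CCc1c(O[Si](C(C)C)(C(C)C)C(C)C)ccc([C@@H]2COc3c(ccc(O[Si](C(C)C)(C(C)C)C(C)C)c3CC=C(C)C)C2)c1O
A6 | alternative 3 | methyl 2-diazo-2-{2-[2-(tert-butyldimethylsilyloxy)-4-(methoxymethoxy)-3-(3-methylbut-2-en-1-yl)benzyloxy]-4-(methoxymethoxy)-3-(3-methylbut-2-en-1-yl)phenyl}acetate | COC(=O)C(=[N+]=[N-])c1ccc(OCOC)c(CC=C(C)C)c1OCc1ccc(OCOC)c(CC=C(C)C)c1O[Si](C)(C)C(C)(C)C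
A7 | alternative 3 | methyl cis-2-[2-(tert-butyldimethylsilyloxy)-4-(methoxymethoxy)-3-(3-methylbut-2-en-1-yl)phenyl]-6-(methoxymethoxy)-7-(3-methylbut-2-en-1-yl)-2,3-dihydrobenzofuran-3-carboxylate, configuration as drawn | COC(=O)[C@@H]1[C@H](c3ccc(OCOC)c(CC=C(C)C)c3O[Si](C)(C)C(C)(C)C)Oc2c1ccc(OCOC)c2CC=C(C)C
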